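**Retrosynthetic overview**
1. Target 18 ⇐ global desilylation of the tris-silyl flavanone 17.
2. The pyranone ring (the only ring made, and made last) is closed at C3–C4. The aldehyde carbon of 14, made nucleophilic as its carbene (Breslow) adduct, attacks the CH2–halide carbon; both carbons are electrophilic in normal polarity.
3. 14 ⇐ Mitsunobu etherification (inversion) of (S)-chlorohydrin 11 with salicylaldehyde 13. The C2 centre comes from Ru transfer hydrogenation of chloroketone 10.
4. 10 ⇐ aryllithium + Weinreb chloroacetamide 8. The side-chain carbinol comes from Shi epoxidation of one prenyl group, then silyl-triflate epoxide → allylic silyl ether isomerisation.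
5. B ring ⇐ 4-bromophenol + 2 prenyl bromide; A ring ⇐ 2,4-dihydroxybenzaldehyde.

Assumption: minor stereoisomers from the two independent catalyst-controlled steps (3 and 6) are removed by chromatography or crystallisation of 11 or 17, not counted as steps.

Abbreviations: TBS = tert-butyldimethylsilyl; TIPS = triisopropylsilyl; prenyl = 3-methylbut-2-en-1-yl; ArB = 4-(TBSO)-3-[(2R)-2-(TBSO)-3-methylbut-3-en-1-yl]-5-prenylphenyl.

**Step 1**
Reactants: 1 4-bromophenol; 2 prenyl bromide (1-bromo-3-methylbut-2-ene, 2.4 equiv)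
Product: 3 4-bromo-2,6-bis(3-methylbut-2-en-1-yl)phenol
Conditions: NaH (2.4 equiv, two charges), toluene, 0 °C → rt
Reagents that add atoms: none
Why: ortho-selective C-alkylation of the tight sodium phenoxide ion pair in a non-polar solvent (para position blocked by Br), repeated once in the same pot; moderate yield is accepted on cheap material.

**Step 2**
Reactants: 3 4-bromo-2,6-bis(3-methylbut-2-en-1-yl)phenol
Product: 4 [4-bromo-2,6-bis(3-methylbut-2-en-1-yl)phenoxy](tert-butyl)dimethylsilane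
Conditions: NaH, TBSCl, THF, 0 °C → rt
Reagents that add atoms: tert-butyldimethylsilyl chloride, CC(C)(C)[Si](C)(C)Cl
Why: O-silylation of the hindered phenoxide; the phenol must be masked so it cannot open the epoxide made next.

**Step 3**
Reactants: 4 [4-bromo-2,6-bis(3-methylbut-2-en-1-yl)phenoxy](tert-butyl)dimethylsilane
Product: 5 tert-butyl{4-bromo-2-{[(2R)-3,3-dimethyloxiran-2-yl]methyl}-6-(3-methylbut-2-en-1-yl)phenoxy}dimethylsilane
Conditions: D-fructose-derived Shi ketone (30 mol%), Oxone (≈0.45 equiv KHSO5), K2CO3, Bu4NHSO4, MeCN–DMM/aq. Na2B4O7–EDTA (pH 10.5), 0 °C; unreacted 4 recovered and recycled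
Reagents that add atoms: Oxone (potassium peroxymonosulfate), [K+].[O-]S(=O)(=O)OO
Why: Shi asymmetric epoxidation, in which the chiral dioxirane attacks the trisubstituted alkene through the spiro transition state and sets the (R) centre by catalyst control; the two prenyl groups are homotopic, so partial conversion gives one mono-epoxide (statistical ceiling about 45–50% per pass).

**Step 4**
Reactants: 5 tert-butyl{4-bromo-2-{[(2R)-3,3-dimethyloxiran-2-yl]methyl}-6-(3-methylbut-2-en-1-yl)phenoxy}dimethylsilane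
Product: 7 tert-butyl{4-bromo-2-[(2R)-2-(tert-butyldimethylsilyloxy)-3-methylbut-3-en-1-yl]-6-(3-methylbut-2-en-1-yl)phenoxy}dimethylsilane, via tertiary triflate 6 (not isolated)
Conditions: TBSOTf, 2,6-lutidine, toluene, −78 °C; then DBU, → rt
Reagents that add atoms: tert-butyldimethylsilyl triflate, CC(C)(C)[Si](C)(C)OS(=O)(=O)C(F)(F)F
Why: Noyori-type silyl triflate/amidine isomerisation of an epoxide to an allylic silyl ether, in which the tertiary C–O bond opens and DBU removes a methyl proton; the secondary C–O bond is never broken, so the (R) centre is retained and arrives already protected.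

**Step 5**
Reactants: 7 tert-butyl{4-bromo-2-[(2R)-2-(tert-butyldimethylsilyloxy)-3-methylbut-3-en-1-yl]-6-(3-methylbut-2-en-1-yl)phenoxy}dimethylsilane; 8 2-chloro-N-methoxy-N-methylacetamide
Product: 10 2-chloro-1-ArB-ethan-1-one, via aryllithium 9 (not isolated)
Conditions: t-BuLi (2.1 equiv), THF, −78 °C; then 8, −78 → −20 °C; aq. NH4Cl
Reagents that add atoms: none
Why: bromine–lithium exchange followed by Weinreb amide acylation, where the chelated tetrahedral intermediate prevents over-addition and releases the α-chloroketone on quench.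

**Step 6**
Reactants: 10 2-chloro-1-ArB-ethan-1-one
Product: 11 (1S)-2-chloro-1-ArB-ethan-1-ol
Conditions: RuCl(p-cymene)[(R,R)-TsDPEN] (1 mol%), HCO2H–Et3N (5:2), EtOAc, rt
Reagents that add atoms: none
Why: Noyori–Ikariya asymmetric transfer hydrogenation, in which the (R,R)-Ru hydride reduces the aryl ketone face fixed by the aryl CH/π contact and gives the (S)-chlorohydrin under catalyst control, leaving the alkenes untouched.

**Step 7**
Reactants: 12 2,4-dihydroxybenzaldehyde
Product: 13 2-hydroxy-4-(triisopropylsilyloxy)benzaldehyde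
Conditions: TIPSCl (1.05 equiv), imidazole, CH2Cl2, 0 °C
Reagents that add atoms: triisopropylsilyl chloride, CC(C)[Si](Cl)(C(C)C)C(C)C
Why: selective silylation of the 4-OH, because the 2-OH is hydrogen-bonded to the aldehyde and much less nucleophilic.

**Step 8**
Reactants: 11 (1S)-2-chloro-1-ArB-ethan-1-ol; 13 2-hydroxy-4-(triisopropylsilyloxy)benzaldehyde
Product: 14 2-[(1R)-2-chloro-1-ArB-ethoxy]-4-(triisopropylsilyloxy)benzaldehyde
Conditions: PPh3, DIAD, toluene, 0 °C → rt
Reagents that add atoms: none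
Why: Mitsunobu etherification, in which the acidic salicylaldehyde phenol displaces the oxyphosphonium by SN2 with inversion ((S)-carbinol → (R)-ether, the spatial arrangement of the 2S flavanone), while the β-chlorine and the twisted hindered silyloxy group disfavour benzylic ionisation.

**Step 9 (key step)**
Reactants: 14 2-[(1R)-2-chloro-1-ArB-ethoxy]-4-(triisopropylsilyloxy)benzaldehyde
Product: 17 (2S)-2-ArB-7-(triisopropylsilyloxy)chroman-4-one, via primary iodide 15 (not isolated), via Breslow intermediate 16 (not isolated)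
Conditions: 3,4-dimethyl-5-(2-hydroxyethyl)thiazolium iodide (20 mol%), NaI (20 mol%), i-Pr2NEt (1.5 equiv), 1,4-dioxane, 70 °C, Ar
Reagents that add atoms: none
Why: Proposed new method: the thiazol-2-ylidene adds to the aldehyde to give Breslow intermediate 16, an acyl anion equivalent whose carbon displaces the primary halide (iodide from in-situ Finkelstein exchange) in a 6-exo-tet SN2 that forms C3–C4, closes the pyranone and releases the carbene, with C2 untouched and so retained as (S) under the weak amine base; the closest known reaction type is the NHC-catalysed intramolecular nucleophilic substitution of 2-(2-halo- or 2-sulfonyloxy-ethoxy)benzaldehydes to chroman-4-ones, extended here to a tether bearing an aryl-substituted stereocentre.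

**Step 10**
Reactants: 17 (2S)-2-ArB-7-(triisopropylsilyloxy)chroman-4-one
Product: 18 (2S)-7-hydroxy-2-{4-hydroxy-3-[(2R)-2-hydroxy-3-methylbut-3-en-1-yl]-5-(3-methylbut-2-en-1-yl)phenyl}chroman-4-one (CNP0169187.1)
Conditions: HF·pyridine, pyridine, THF, 0 °C → rt
Reagents that add atoms: none
Why: fluoride-mediated cleavage of all three silyl ethers under buffered, non-basic conditions, so no 4'-phenoxide forms that could open the flavanone and racemise C2, and the prenyl and allylic alcohol groups are not exposed to strong acid.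

**Compound list**
1 | 4-bromophenol | Oc1ccc(Br)cc1 | starting material
2 | prenyl bromide (1-bromo-3-methylbut-2-ene) | CC(C)=CCBr | starting material
3 | 4-bromo-2,6-bis(3-methylbut-2-en-1-yl)phenol | CC(C)=CCc1cc(Br)cc(CC=C(C)C)c1O | intermediate
4 | [4-bromo-2,6-bis(3-methylbut-2-en-1-yl)phenoxy](tert-butyl)dimethylsilane | CC(C)=CCc1cc(Br)cc(CC=C(C)C)c1O[Si](C)(C)C(C)(C)C | intermediate
5 | tert-butyl{4-bromo-2-{[(2R)-3,3-dimethyloxiran-2-yl]methyl}-6-prenylphenoxy}dimethylsilane | CC1(C)O[C@@H]1Cc1cc(Br)cc(CC=C(C)C)c1O[Si](C)(C)C(C)(C)C | intermediate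
6 | (3R)-4-[5-bromo-2-(TBSO)-3-prenylphenyl]-3-(TBSO)-2-methylbutan-2-yl triflate (formed in situ) | CC(C)(OS(=O)(=O)C(F)(F)F)[C@H](O[Si](C)(C)C(C)(C)C)Cc1cc(Br)cc(CC=C(C)C)c1O[Si](C)(C)C(C)(C)C | intermediate
7 | tert-butyl{4-bromo-2-[(2R)-2-(TBSO)-3-methylbut-3-en-1-yl]-6-prenylphenoxy}dimethylsilane (ArB–Br) | C=C(C)[C@H](O[Si](C)(C)C(C)(C)C)Cc1cc(Br)cc(CC=C(C)C)c1O[Si](C)(C)C(C)(C)C | intermediate
8 | 2-chloro-N-methoxy-N-methylacetamide | CON(C)C(=O)CCl | starting material
9 | aryllithium ArB–Li (formed in situ) | C=C(C)[C@H](O[Si](C)(C)C(C)(C)C)Cc1cc([Li])cc(CC=C(C)C)c1O[Si](C)(C)C(C)(C)C | intermediate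
10 | 2-chloro-1-ArB-ethan-1-one | C=C(C)[C@H](O[Si](C)(C)C(C)(C)C)Cc1cc(C(=O)CCl)cc(CC=C(C)C)c1O[Si](C)(C)C(C)(C)C | intermediate
11 | (1S)-2-chloro-1-ArB-ethan-1-ol | C=C(C)[C@H](O[Si](C)(C)C(C)(C)C)Cc1cc([C@H](O)CCl)cc(CC=C(C)C)c1O[Si](C)(C)C(C)(C)C | intermediate
12 | 2,4-dihydroxybenzaldehyde | O=Cc1ccc(O)cc1O | starting material
13 | 2-hydroxy-4-(triisopropylsilyloxy)benzaldehyde | O=Cc1ccc(O[Si](C(C)C)(C(C)C)C(C)C)cc1O | intermediate
14 | 2-[(1R)-2-chloro-1-ArB-ethoxy]-4-(triisopropylsilyloxy)benzaldehyde | C=C(C)[C@H](O[Si](C)(C)C(C)(C)C)Cc1cc([C@@H](Oc2cc(O[Si](C(C)C)(C(C)C)C(C)C)ccc2C=O)CCl)cc(CC=C(C)C)c1O[Si](C)(C)C(C)(C)C | intermediate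
15 | 2-[(1R)-2-iodo-1-ArB-ethoxy]-4-(triisopropylsilyloxy)benzaldehyde (formed in situ) | C=C(C)[C@H](O[Si](C)(C)C(C)(C)C)Cc1cc([C@@H](Oc2cc(O[Si](C(C)C)(C(C)C)C(C)C)ccc2C=O)CI)cc(CC=C(C)C)c1O[Si](C)(C)C(C)(C)C | intermediate
16 | Breslow intermediate: enaminol of 15 with 3,4-dimethyl-5-(2-hydroxyethyl)thiazol-2-ylidene (formed in situ) | C=C(C)[C@H](O[Si](C)(C)C(C)(C)C)Cc1cc([C@@H](Oc2cc(O[Si](C(C)C)(C(C)C)C(C)C)ccc2C(O)=C2SC(CCO)=C(C)N2C)CI)cc(CC=C(C)C)c1O[Si](C)(C)C(C)(C)C | intermediate
17 | (2S)-2-ArB-7-(triisopropylsilyloxy)chroman-4-one | C=C(C)[C@H](O[Si](C)(C)C(C)(C)C)Cc1cc([C@@H]2CC(=O)c3ccc(O[Si](C(C)C)(C(C)C)C(C)C)cc3O2)cc(CC=C(C)C)c1O[Si](C)(C)C(C)(C)C | intermediate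
18 | (2S)-7-hydroxy-2-{4-hydroxy-3-[(2R)-2-hydroxy-3-methylbut-3-en-1-yl]-5-(3-methylbut-2-en-1-yl)phenyl}chroman-4-one | C=C(C)[C@H](O)Cc1cc([C@@H]2CC(=O)c3ccc(O)cc3O2)cc(CC=C(C)C)c1O | target

**Totals**
Total steps: 10. Longest linear sequence: 9 (steps 1–6, 8, 9, 10); step 7 is a one-step side branch.

**Three steps most likely to fail**

Step 9 (carbene-catalysed ring closure). The risks are slow SN2 at the β-branched, β-oxygenated CH2X, loss of HX to the α-aryloxystyrene, alkylation of the carbene, and base-induced retro-oxa-Michael opening of 17 that would erode C2. The fallback sets out from 14 and returns at 17. The aldehyde is converted with propane-1,3-dithiol (cat. I2, CHCl3) into the 2-aryl-1,3-dithiane F1. n-BuLi (THF, −78 → 0 °C) gives the 2-lithiodithiane, a stoichiometric masked acyl anion, which closes the ring by intramolecular alkylation of the CH2Cl carbon to give the spiro-dithiane F2. MeI/CaCO3 in aqueous MeCN then unmasks ketone 17.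

Step 8 (Mitsunobu ether formation). The risks are partial ionisation of the para-silyloxybenzylic oxyphosphonium (loss of ee) and elimination. The fallback sets out from 7 and returns at 17, bypassing steps 5, 6, 8 and 9. Br/Li exchange (t-BuLi), B(OiPr)3 and mild hydrolysis give the arylboronic acid F3. Purchased 7-hydroxychromone F4 is silylated (TIPSCl, imidazole) to 7-(triisopropylsilyloxy)chromone F5. Pd(OCOCF3)2/t-BuPyOx-catalysed asymmetric conjugate addition of F3 to F5 (NH4PF6, H2O, ClCH2CH2Cl, 60 °C) forms the C2–aryl bond and the 2S centre directly, giving 17. The ligand antipode expected to give 2S is (R)-t-BuPyOx, by analogy with cyclic enones; this should be confirmed on a model.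

Step 4 (epoxide → allylic silyl ether). The risks are hydride shift to the ketone, proton loss towards the benzylic CH2, and Friedel–Crafts capture of the tertiary cation. The fallback sets out from 5 and returns at 7. Et2Al–TMP (toluene, 0 °C) effects an amide-base syn-β-elimination through a cyclic transition state with no cationic intermediate, removing a methyl proton to give the free (R)-allylic alcohol F6. TBSCl/imidazole (DMF) then gives 7.

**Further compounds**
F1 | step 9 | 2-{2-[(1R)-2-chloro-1-ArB-ethoxy]-4-(triisopropylsilyloxy)phenyl}-1,3-dithiane | C=C(C)[C@H](O[Si](C)(C)C(C)(C)C)Cc1cc([C@@H](Oc2cc(O[Si](C(C)C)(C(C)C)C(C)C)ccc2C2SCCCS2)CCl)cc(CC=C(C)C)c1O[Si](C)(C)C(C)(C)C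
F2 | step 9 | (2S)-2-ArB-7-(triisopropylsilyloxy)spiro[chromane-4,2'-[1,3]dithiane] | C=C(C)[C@H](O[Si](C)(C)C(C)(C)C)Cc1cc([C@@H]2CC3(SCCCS3)c3ccc(O[Si](C(C)C)(C(C)C)C(C)C)cc3O2)cc(CC=C(C)C)c1O[Si](C)(C)C(C)(C)C
F3 | step 8 | ArB–B(OH)2 (arylboronic acid from 7) | C=C(C)[C@H](O[Si](C)(C)C(C)(C)C)Cc1cc(B(O)O)cc(CC=C(C)C)c1O[Si](C)(C)C(C)(C)C
F4 | step 8 | 7-hydroxychromone (7-hydroxy-4H-chromen-4-one, purchased) | O=c1ccoc2cc(O)ccc12
F5 | step 8 | 7-(triisopropylsilyloxy)-4H-chromen-4-one | O=c1ccoc2cc(O[Si](C(C)C)(C(C)C)C(C)C)ccc12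
F6 | step 4 | (2R)-1-[5-bromo-2-(TBSO)-3-prenylphenyl]-3-methylbut-3-en-2-ol | C=C(C)[C@H](O)Cc1cc(Br)cc(CC=C(C)C)c1O[Si](C)(C)C(C)(C)C
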